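(The numbers in the tables were computed from invented constants; scatter was added.)

- The pitfall with a bending curve is to draw one mean rate through it. Thursday's starting material falls from its charge to 38% in 3.00 h, a logarithmic mean of 0.323 h⁻¹, and this bench rule carried on to 10 h leaves 3.97%.

| setting | Thursday's | Monday's | flask |
|---|---|---|---|
| starting material | 0.30 M | 0.30 M | 0.30 M |
| reagent | 0.90 M | 0.45 M | 0.900 M |
| remark | the very flask that is asked about, followed so far | run made earlier |  |
| time |  |  | 10 h |

| run | time / h | starting material / % | mono adduct / % | double product / % |
|---|---|---|---|---|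
| Thursday's | 0.200 | 83 | 14 | 1 |
| Thursday's | 0.667 | 71 | 23 | 1 |
| Thursday's | 1.00 | 60 | 22 | 3 |
| Thursday's | 1.50 | 52 | 30 | 6 |
| Thursday's | 2.50 | 42 | 36 | 8 |
| Thursday's | 3.00 | 38 | 34 | 11 |
| Monday's | 0.500 | 86 | 11 | 2 |
| Monday's | 1.33 | 73 | 18 | 2 |
| Monday's | 2.50 | 68 | 22 | 1 |
| Monday's | 4.00 | 51 | 27 | 10 |
| Monday's | 5.00 | 43 | 31 | 2 |
| Monday's | 8.00 | 34 | 37 | 9 |

(standard deviation of a reading: 2 percentage points)

* how much starting material there is at 10 h, in percent of the starting material charged
* how much mono adduct there is at 10 h, in percent of the starting material charged
* how much double product there is at 10 h, in percent of the starting material charged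
* how much triple product there is at 10 h, in percent of the starting material charged

- a reading or a percentage of mono adduct counts all its forms, free or not

- I check what the mean hides. In Thursday's run the stretch up to 1.00 h reads 0.511 h⁻¹, but the stretch from there to 3.00 h reads 0.228 h⁻¹. The early reading is 2.24 times the later one, so one mean does not hold across Thursday's curve, and it stands a factor of 1.42 above the later reading.
- So I drop the early stretch and divide the later rate by the reagent charged. This gives the late constant per molar reagent charged, a pseudo-first-order reading, of 0.254 L mol⁻¹ h⁻¹.
- Monday's run, with 0.45 M of reagent, read from 1.33 h to 8.00 h, gives 0.255 L mol⁻¹ h⁻¹, which matches.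
- Starting from Thursday's last reading, this constant puts the starting material at 7.68% at 10 h, and that is the figure I commit to.
- The forecast gives 13% starting material, 21% mono adduct, 16% double product and 50% triple product, with the words “Extrapolating between second-order-like and late exponential behaviour”.
- Thursday's flask gives 7.91% starting material, 35.6% mono adduct, 27.6% double product and 4.78% triple product.

    starting material + reagent → mono adduct (k = 0.0290 L mol⁻¹ min⁻¹)
    mono adduct ⇌ isomer of the product (K = 0.480, k = 0.0270 min⁻¹)
    reagent + triple product → tetra adduct (k = 0.0430 L mol⁻¹ min⁻¹)
    crystals ⇌ mono adduct, rate k4*(cs4 - [mono adduct]) while solid is left; crystals form when [mono adduct] > cs4 (solubility = 0.180 M, k = 2.30 min⁻¹)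
    reagent ⇌ dormant form (K = 3.30, k = 0.0980 min⁻¹)
    reagent + mono adduct → double product (k = 0.0140 L mol⁻¹ min⁻¹)
    reagent + double product → triple product (k = 0.00990 L mol⁻¹ min⁻¹)

- My figure for the starting material in Thursday's flask lies 0.23 percentage points below what that flask holds. The neighbour flask has 0.23 M of reagent and is otherwise charged the same. It has no readings, so I start from its charge, and the same constant gives 55.8%. That flask holds 56.3% of starting material at 10.0 h.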